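## The problem

Selaginellin F (25) is an achiral polyphenol built on a benzene ring A with four contiguous substituents. C1 carries the diarylmethylene carbon Cm of a para-quinone methide, C2 the 2,4-dihydroxyphenyl ring B, C5 a hydroxymethyl group and C6 a (4-hydroxyphenyl)ethynyl group; C3 and C4 carry hydrogen. There is no stereocentre and no double-bond geometry to set. The Cm=C bond ends in a symmetrical cyclohexadienone, and a proton shift interchanges that dienone with the 4-hydroxyphenyl group on Cm, so both rings can come from one symmetrical diaryl ketone. The task is therefore regiochemical and steric: C1 and C6 are each flanked on both sides, and the bonds needed there join ring A to a carbon bearing two more aryl groups and to an sp carbon. The quinone methide is electrophilic at Cm. It adds water and alcohols and can be captured by the ortho hydroxyl of ring B to close a 6H-benzo[c]chromene, so it has to be released last. The alkyne lies between a benzylic alcohol and, in any precursor, the Cm carbinol, and can suffer 5-exo-dig attack by an alkoxide under strong base or π-acidic metals. The resorcinol ring and the benzylic position of ring A (para to the C2 oxygen) rule out oxidants such as DDQ and free formaldehyde under acid. The enabling feature is that C1 and C6 are adjacent and carry one carbon substituent that can arrive as a nucleophile (the acetylide at C6) and one that can arrive as an electrophile (the ketone carbon Cm at C1). That is the pattern of an aryne across C1–C6, and an oxygen placed on C2, later exchanged for ring B, polarises that aryne so that the nucleophile goes to C6.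

## Retrosynthesis

**Unveiling (25 from 23).** Only C–O bonds are cut. All six hydroxyls are carried as methoxymethyl (MOM) ethers and Cm as a tertiary carbinol. One acidic operation in methanol should remove the acetals, pass through hexahydroxy carbinol 24 and lose water across Cm to give the quinone methide. Methyl ethers would demand BBr3, which endangers the benzylic alcohol and the alkyne. Silyl ethers would not survive the organomagnesium chemistry as reliably. Methanol as solvent is required so that the formaldehyde equivalents leave as dimethoxymethane and do not alkylate the resorcinol ring.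

**Ring B (23 from 18 and 22).** The C2–C1' biaryl bond is cut to aryl triflate 18 and pinacol boronate 22 (Suzuki–Miyaura coupling). This bond is made last among the C–C bonds because C2 must carry oxygen while the aryne is generated. The same oxygen then becomes the leaving group. Boronate 22 comes from 4-bromoresorcinol (19) through bis-MOM ether 20 and aryllithium 21. The coupling has to tolerate the free tertiary carbinol on the neighbouring carbon.

**Handle exchange (18 from 17 from 16).** The triflate comes from phenol 17, and 17 from allyl ether 16. An allyl ether is preferred to a 4-methoxybenzyl ether. Oxidative removal with DDQ would attack the benzylic CH2OMOM position of ring A, which is para to the C2 oxygen, and the freed para-hydroxybenzyl ether even more readily. Zerovalent palladium with an amine removes allyl under basic, non-oxidising conditions that also protect the acid-labile carbinol.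

**Key disconnection (16 from 11, 3 and 5).** The C6–C(sp) and C1–Cm bonds are cut together. Ring A becomes aryne 14, generated from 2-iodoaryl 4-chlorobenzenesulfonate 11 by way of arylmagnesium 13. The alkynyl group comes from alkynylmagnesium chloride 12, made from alkyne 3. Cm comes from ketone 5, which traps arylmagnesium 15. The neighbouring option, two successive cross-couplings on a 1,6-dihalide, would have to tell apart two adjacent hindered positions and would still need an aryl-metal addition to the ketone. The aryne route makes both bonds in one flask and fixes their order by polarity. The precursors are a trisubstituted iodoarene, a terminal alkyne and a symmetrical benzophenone, all far simpler than 16. The forward reaction must put the acetylide on C6 only and must let a doubly ortho-substituted arylmagnesium add to a diaryl ketone.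

**Ring A precursor (11 from 6).** The substitution pattern of 11 maps onto 2,4-dihydroxybenzaldehyde (6): the formyl group becomes the C5 CH2OMOM, O-2 the sulfonate on C6, C3 the iodinated C1 and O-4 the C2 allyloxy group. Iodination between the two oxygens gives 7. The unchelated 4-hydroxyl is allylated (8), the chelated 2-hydroxyl sulfonylated (9), the aldehyde reduced (10) and the alcohol protected (11).

**Partners (3 from 1; 5 from 4).** Alkyne 3 is reached from 4-hydroxybenzaldehyde (1) by MOM protection (2) and one-carbon homologation. Ketone 5 is the bis-MOM ether of 4,4'-dihydroxybenzophenone (4).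

## Roads not taken

**Alternative 1:** Ring A is cut at C1–C2, C3–C4 and C5–C6 and assembled by [2+2+2] cyclotrimerisation. The precursor is the triyne ester A1, 2-ethynyl-5-(methoxymethoxy)phenyl 3-[diisopropyl(prop-2-yn-1-yloxy)silyl]propiolate. RhCl(PPh3)3 (monovalent rhodium) would join its three alkynes to give A2, a 3-(methoxymethoxy)-6H-benzo[c]chromen-6-one with a 1,1-diisopropyl-oxasilole fused across C5 and C6 of ring A.
- Merits: the two tethers fix every position of ring A, so there is no regiochemical question. The lactone carbonyl is Cm at the right oxidation level to take up two identical aryl nucleophiles. Ring B is present from the start.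
- Weak points: the key step delivers only the core. The silicon on C6 must still be turned into a halide and then into the arylethynyl group by a Sonogashira coupling at the most crowded position of the molecule, next to the new diarylcarbinol. The aryl propiolate A1 is itself a labile, multi-step substrate.
- Comparison: this road is better in regiochemical certainty and builds ring A de novo. The chosen plan depends on aryne polarisation, but it places the alkynyl group and the complete triarylcarbinol in one flask on a ring bought as a cheap resorcinol aldehyde, and it needs no late coupling at C6.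

**Alternative 2:** Ring A is cut at C1–C2 and C5–C6. The diynone A3, 1,5-bis[4-(methoxymethoxy)phenyl]penta-2,4-diyn-1-one, and the (E,E)-diene A4, the tert-butyldimethylsilyl ether of 5-[2,4-bis(methoxymethoxy)phenyl]penta-2,4-dien-1-ol, would combine in a [4+2] cycloaddition at the carbonyl-conjugated triple bond (heat or Me2AlCl). DDQ in the same flask would aromatise the adduct to the ketone A5.
- Merits: it is highly convergent. Ring B, the arylethynyl group and one Cm aryl group arrive in the key step, and no cross-coupling on the crowded ring is needed. After A5 only an aryl-metal addition and deprotection remain, so this road is shorter after its key step than the chosen one.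
- Weak points: the aryl terminus of A4 favours the required orientation, but the CH2O-substituted terminus opposes it, so the regiochemistry is not assured. A3 is a sensitive acceptor with two triple bonds open to cycloaddition and conjugate addition. Me2AlCl threatens the MOM acetals, and DDQ meets several electron-rich arenes. The last aryl group must then add to a ketone flanked by ring B and the alkyne.
- Comparison: the chosen plan sets against the shorter endgame a regiochemistry controlled by a single oxygen substituent, stable and easily made precursors, and formation of the crowded C1–Cm bond from the ring outward by an arylmagnesium species that the aryne step creates in place.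

**Alternative 3:** The C1–Cm bond and the bond between the two future alkyne carbons are formed by a Larock indenone annulation. The ortho-iodobenzaldehyde A6 (ring B on C2, iodine on C1, formyl on C6, CH2OMOM on C5) and the symmetrical alkyne A7, 1,2-bis[4-(methoxymethoxy)phenyl]ethyne, would react under Pd(OAc)2, NaOAc and n-Bu4NCl. The C1 arylpalladium adds across A7, and the vinylpalladium adds to the formyl group to close the indenone A8.
- Merits: a symmetrical alkyne removes any regiochemical issue. The annulation is a mild, catalytic and well-behaved way to make the hindered C1–Cm bond, and ring B is in place early.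
- Weak points: A6 needs its own synthesis with iodine wedged between ring B and the formyl group. A8 holds the atoms in the wrong connectivity, so the C2=C3 bond of the indenone must be cleaved oxidatively in the presence of five electron-rich MOM-protected arenes. The resulting diketone must then be converted into the alkyne, and an aryl group added selectively to one of three carbonyl groups.
- Comparison: in step count and chemoselectivity this road is clearly behind the chosen plan. Its one advantage, a catalytic C1–Cm bond formation under mild conditions, is offset in the chosen plan by making that bond and the C6–C(sp) bond in one operation without any later skeletal reorganisation.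

Key step: step 9

Assumption: 25 is taken to rest as the open para-quinone methide drawn for the natural product, with the ring B hydroxyl free; equivalents quoted are planning values.

## Route

Step 1
Reactants: 1 4-hydroxybenzaldehyde
Product: 2 4-(methoxymethoxy)benzaldehyde
Conditions: MOMCl, iPr2NEt, CH2Cl2, 0 °C to rt
Reagents that add atoms: chloromethyl methyl ether, COCCl
Why: O-alkylation of the phenol by the reactive α-chloro ether (Williamson-type acetal formation); the aldehyde is untouched under amine base.

Step 2
Reactants: 2 4-(methoxymethoxy)benzaldehyde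
Product: 3 1-ethynyl-4-(methoxymethoxy)benzene
Conditions: dimethyl (1-diazo-2-oxopropyl)phosphonate, K2CO3, MeOH, rt
Reagents that add atoms: dimethyl (1-diazo-2-oxopropyl)phosphonate, COP(=O)(OC)C(=[N+]=[N-])C(C)=O
Why: Seyferth–Gilbert homologation in the Ohira–Bestmann variant; the non-enolisable aryl aldehyde is an ideal substrate, and the aryl MOM ether is stable to carbonate in methanol.

Step 3
Reactants: 4 4,4'-dihydroxybenzophenone
Product: 5 bis[4-(methoxymethoxy)phenyl]methanone
Conditions: MOMCl (2.4 equiv), iPr2NEt, CH2Cl2, 0 °C to rt
Reagents that add atoms: chloromethyl methyl ether, COCCl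
Why: Double O-alkylation of two equivalent, acidic para-acyl phenols; the diaryl ketone is inert to the conditions.

Step 4
Reactants: 6 2,4-dihydroxybenzaldehyde
Product: 7 2,4-dihydroxy-3-iodobenzaldehyde
Conditions: I2, HIO3, EtOH/H2O, rt to 40 °C
Reagents that add atoms: iodine, II; iodic acid, OI(=O)=O
Why: Electrophilic aromatic iodination with iodine and iodic acid; in chelated 2-hydroxyaryl carbonyl compounds the position between the two oxygens is the classical site of substitution, and the deactivating formyl group limits over-iodination when the reagent is kept substoichiometric.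

Step 5
Reactants: 7 2,4-dihydroxy-3-iodobenzaldehyde
Product: 8 2-hydroxy-3-iodo-4-(prop-2-en-1-yloxy)benzaldehyde
Conditions: allyl bromide (1.05 equiv), KHCO3, DMF, rt to 40 °C
Reagents that add atoms: allyl bromide, C=CCBr
Why: Williamson etherification; the 4-hydroxyl is the more acidic and is not tied up in the hydrogen bond to the formyl group, so a weak base alkylates it selectively, as is usual for 2,4-dihydroxyaryl carbonyl compounds.

Step 6
Reactants: 8 2-hydroxy-3-iodo-4-(prop-2-en-1-yloxy)benzaldehyde
Product: 9 6-formyl-2-iodo-3-(prop-2-en-1-yloxy)phenyl 4-chlorobenzenesulfonate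
Conditions: 4-ClC6H4SO2Cl, Et3N, DMAP (cat.), CH2Cl2, 0 °C to rt
Reagents that add atoms: 4-chlorobenzenesulfonyl chloride, O=S(=O)(Cl)c1ccc(Cl)cc1
Why: Sulfonylation of the remaining phenol with DMAP catalysis; the arenesulfonate is chosen because it survives hydride and Grignard reagents at low temperature yet leaves readily from an ortho-magnesiated arene.

Step 7
Reactants: 9 6-formyl-2-iodo-3-(prop-2-en-1-yloxy)phenyl 4-chlorobenzenesulfonate
Product: 10 6-(hydroxymethyl)-2-iodo-3-(prop-2-en-1-yloxy)phenyl 4-chlorobenzenesulfonate
Conditions: NaBH4, THF/MeOH, 0 °C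
Reagents that add atoms: none
Why: Borohydride reduction of an aryl aldehyde; aryl iodide, aryl sulfonate and allyl ether are inert to NaBH4 at 0 °C, and the short cold reaction limits sulfonyl transfer to the new alkoxide.

Step 8
Reactants: 10 6-(hydroxymethyl)-2-iodo-3-(prop-2-en-1-yloxy)phenyl 4-chlorobenzenesulfonate
Product: 11 2-iodo-6-[(methoxymethoxy)methyl]-3-(prop-2-en-1-yloxy)phenyl 4-chlorobenzenesulfonate
Conditions: MOMCl, iPr2NEt, CH2Cl2, 0 °C to rt
Reagents that add atoms: chloromethyl methyl ether, COCCl
Why: Standard acetal protection of a primary benzylic alcohol; the MOM group removes the acidic proton before the organomagnesium step and offers a Lewis-basic site beside the future C6.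

Step 9
Reactants: 11 2-iodo-6-[(methoxymethoxy)methyl]-3-(prop-2-en-1-yloxy)phenyl 4-chlorobenzenesulfonate; 3 1-ethynyl-4-(methoxymethoxy)benzene; 5 bis[4-(methoxymethoxy)phenyl]methanone
Product: 16 {5-[(methoxymethoxy)methyl]-6-{[4-(methoxymethoxy)phenyl]ethynyl}-2-(prop-2-en-1-yloxy)phenyl}bis[4-(methoxymethoxy)phenyl]methanol, via alkynylmagnesium chloride 12 (not isolated), via magnesiated aryl sulfonate 13 (not isolated), via aryne 14 (not isolated), via arylmagnesium adduct 15 (not isolated)
Conditions: 3 (2.5 equiv), iPrMgCl (2.5 equiv), THF, 0 °C to rt; separately 11, iPrMgCl (1.05 equiv), THF, −78 °C; combine, −78 °C to rt; then 5 (4 equiv), THF, 0 to 40 °C; aq NH4Cl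
Reagents that add atoms: none
Why: iPrMgCl deprotonates 3 to 12, and at −78 °C exchanges the iodine of 11, which is activated by two flanking oxygen substituents, to give 13; this species persists in the cold because 4-chlorobenzenesulfonate is only a moderate leaving group. On warming in the presence of 12, 13 loses the sulfonate to give aryne 14 across C1–C6. The allyloxy group on C2 withdraws σ-density and distorts the aryne so that the distal carbon C6 is the electrophilic one; attack there puts the carbanion on C1 beside oxygen, where it is inductively stabilised and chelated, and the C5 CH2OMOM oxygen can pre-coordinate the slim sp nucleophile, so 15 should form as one regioisomer. 15 has no β-hydrogen and 5 is non-enolisable, so 1,2-addition is the only productive path and gives 16 after the quench. The reaction type is the known carbomagnesiation of arynes from 2-iodoaryl sulfonates with electrophilic trapping of the new arylmagnesium, here with an alkynylmagnesium nucleophile and a diaryl ketone trap. No ring is closed and no stereocentre is formed; two skeletal bonds (C6–C(sp) and C1–Cm) are made. The step needs acetylide addition to outrun addition of 13 to 14, which the excess of 12 and the slow release of the aryne on warming secure, and it needs exact matching of alkyne and iPrMgCl so that neither free alkyne (a proton source) nor free iPrMgCl (a competing nucleophile) remains. The excess of 5 satisfies surplus 12, which otherwise competes for the ketone, and the tertiary propargylic alcohol so formed is removed by chromatography.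

Step 10
Reactants: 16 {5-[(methoxymethoxy)methyl]-6-{[4-(methoxymethoxy)phenyl]ethynyl}-2-(prop-2-en-1-yloxy)phenyl}bis[4-(methoxymethoxy)phenyl]methanol
Product: 17 2-{hydroxybis[4-(methoxymethoxy)phenyl]methyl}-4-[(methoxymethoxy)methyl]-3-{[4-(methoxymethoxy)phenyl]ethynyl}phenol
Conditions: Pd(PPh3)4 (cat.), morpholine, THF, rt
Reagents that add atoms: none
Why: Tsuji–Trost deallylation of an aryl allyl ether with an amine as allyl acceptor; the medium stays basic and non-oxidising, which protects the acid-labile carbinol, the MOM acetals and the para-oxygenated benzylic ether, and 17 is carried on over base-washed silica to avoid dehydration to an ortho-quinone methide.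

Step 11
Reactants: 17 2-{hydroxybis[4-(methoxymethoxy)phenyl]methyl}-4-[(methoxymethoxy)methyl]-3-{[4-(methoxymethoxy)phenyl]ethynyl}phenol
Product: 18 2-{hydroxybis[4-(methoxymethoxy)phenyl]methyl}-4-[(methoxymethoxy)methyl]-3-{[4-(methoxymethoxy)phenyl]ethynyl}phenyl trifluoromethanesulfonate
Conditions: PhNTf2, Et3N, DMAP (cat.), CH2Cl2, rt
Reagents that add atoms: N-phenylbis(trifluoromethanesulfonimide), O=S(=O)(N(c1ccccc1)S(=O)(=O)C(F)(F)F)C(F)(F)F
Why: Phenol triflation with the mild triflimide reagent, which sulfonylates the phenoxide but neither the hindered tertiary alcohol nor the carbinol carbon, unlike Tf2O, which could ionise the carbinol.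

Step 12
Reactants: 19 4-bromoresorcinol
Product: 20 1-bromo-2,4-bis(methoxymethoxy)benzene
Conditions: MOMCl (2.4 equiv), iPr2NEt, CH2Cl2, 0 °C to rt
Reagents that add atoms: chloromethyl methyl ether, COCCl
Why: Double O-alkylation of both phenols as for 5; the aryl bromide is unaffected.

Step 13
Reactants: 20 1-bromo-2,4-bis(methoxymethoxy)benzene
Product: 22 2-[2,4-bis(methoxymethoxy)phenyl]-4,4,5,5-tetramethyl-1,3,2-dioxaborolane, via aryllithium 21 (not isolated)
Conditions: n-BuLi, THF, −78 °C; iPrOBpin, −78 °C to rt; aq NH4Cl
Reagents that add atoms: 2-isopropoxy-4,4,5,5-tetramethyl-1,3,2-dioxaborolane, CC(C)OB1OC(C)(C)C(C)(C)O1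
Why: Bromine–lithium exchange is faster than MOM-directed deprotonation at −78 °C and gives 21 at the brominated carbon only; borylation with the isopropoxy pinacol borate gives the pinacol ester, which resists protodeboronation better than the free acid of this electron-rich ortho-alkoxy arene.

Step 14
Reactants: 18 2-{hydroxybis[4-(methoxymethoxy)phenyl]methyl}-4-[(methoxymethoxy)methyl]-3-{[4-(methoxymethoxy)phenyl]ethynyl}phenyl trifluoromethanesulfonate; 22 2-[2,4-bis(methoxymethoxy)phenyl]-4,4,5,5-tetramethyl-1,3,2-dioxaborolane
Product: 23 [2',4'-bis(methoxymethoxy)-4-[(methoxymethoxy)methyl]-3-{[4-(methoxymethoxy)phenyl]ethynyl}-[1,1'-biphenyl]-2-yl]bis[4-(methoxymethoxy)phenyl]methanol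
Conditions: Pd(OAc)2, SPhos, K3PO4, THF/H2O, 60 °C
Reagents that add atoms: none
Why: Suzuki–Miyaura coupling of an aryl triflate with an ortho-substituted arylboronate; the bulky electron-rich biarylphosphine is the established answer to ortho-substituted partners, the triflate carbon has only one ortho substituent, and the moderate temperature and phosphate base are chosen to keep the neighbouring tertiary alcohol a spectator.

Step 15
Reactants: 23 [2',4'-bis(methoxymethoxy)-4-[(methoxymethoxy)methyl]-3-{[4-(methoxymethoxy)phenyl]ethynyl}-[1,1'-biphenyl]-2-yl]bis[4-(methoxymethoxy)phenyl]methanol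
Product: 25 selaginellin F, 4-{[2',4'-dihydroxy-4-(hydroxymethyl)-3-[(4-hydroxyphenyl)ethynyl]-[1,1'-biphenyl]-2-yl](4-hydroxyphenyl)methylidene}cyclohexa-2,5-dien-1-one, via hexahydroxy carbinol 24 (not isolated)
Conditions: HCl (conc. aq), MeOH/THF, 40 °C; then aq NaHCO3 to pH 7
Reagents that add atoms: none
Why: Acid-catalysed transacetalisation removes all six MOM groups as dimethoxymethane, so no free formaldehyde meets the resorcinol ring; the doubly para-hydroxylated triarylcarbinol 24 then ionises and loses water (acid-catalysed 1,6-elimination, fuchsone formation) to give the quinone methide, with no stereochemical element to control.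

## Compound list

1 | 4-hydroxybenzaldehyde | O=Cc1ccc(O)cc1 | starting material
2 | 4-(methoxymethoxy)benzaldehyde | COCOc1ccc(C=O)cc1 | intermediate
3 | 1-ethynyl-4-(methoxymethoxy)benzene | COCOc1ccc(C#C)cc1 | intermediate
4 | 4,4'-dihydroxybenzophenone | O=C(c1ccc(O)cc1)c1ccc(O)cc1 | starting material
5 | bis[4-(methoxymethoxy)phenyl]methanone | COCOc1ccc(C(=O)c2ccc(OCOC)cc2)cc1 | intermediate
6 | 2,4-dihydroxybenzaldehyde | O=Cc1ccc(O)cc1O | starting material
7 | 2,4-dihydroxy-3-iodobenzaldehyde | O=Cc1ccc(O)c(I)c1O | intermediate
8 | 2-hydroxy-3-iodo-4-(prop-2-en-1-yloxy)benzaldehyde | C=CCOc1ccc(C=O)c(O)c1I | intermediate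
9 | 6-formyl-2-iodo-3-(prop-2-en-1-yloxy)phenyl 4-chlorobenzenesulfonate | C=CCOc1ccc(C=O)c(OS(=O)(=O)c2ccc(Cl)cc2)c1I | intermediate
10 | 6-(hydroxymethyl)-2-iodo-3-(prop-2-en-1-yloxy)phenyl 4-chlorobenzenesulfonate | C=CCOc1ccc(CO)c(OS(=O)(=O)c2ccc(Cl)cc2)c1I | intermediate
11 | 2-iodo-6-[(methoxymethoxy)methyl]-3-(prop-2-en-1-yloxy)phenyl 4-chlorobenzenesulfonate | C=CCOc1ccc(COCOC)c(OS(=O)(=O)c2ccc(Cl)cc2)c1I | intermediate
12 | {[4-(methoxymethoxy)phenyl]ethynyl}magnesium chloride | COCOc1ccc(C#C[Mg]Cl)cc1 | intermediate
13 | {2-[(4-chlorobenzenesulfonyl)oxy]-3-[(methoxymethoxy)methyl]-6-(prop-2-en-1-yloxy)phenyl}magnesium chloride | C=CCOc1ccc(COCOC)c(OS(=O)(=O)c2ccc(Cl)cc2)c1[Mg]Cl | intermediate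
14 | 3-[(methoxymethoxy)methyl]-6-(prop-2-en-1-yloxy)benzyne (triple bond between C1 and C6 of ring A) | C=CCOC1=CC=C(COCOC)C#C1 | intermediate
15 | {3-[(methoxymethoxy)methyl]-2-{[4-(methoxymethoxy)phenyl]ethynyl}-6-(prop-2-en-1-yloxy)phenyl}magnesium chloride | C=CCOc1ccc(COCOC)c(C#Cc2ccc(OCOC)cc2)c1[Mg]Cl | intermediate
16 | {5-[(methoxymethoxy)methyl]-6-{[4-(methoxymethoxy)phenyl]ethynyl}-2-(prop-2-en-1-yloxy)phenyl}bis[4-(methoxymethoxy)phenyl]methanol | C=CCOc1ccc(COCOC)c(C#Cc2ccc(OCOC)cc2)c1C(O)(c1ccc(OCOC)cc1)c1ccc(OCOC)cc1 | intermediate
17 | 2-{hydroxybis[4-(methoxymethoxy)phenyl]methyl}-4-[(methoxymethoxy)methyl]-3-{[4-(methoxymethoxy)phenyl]ethynyl}phenol | COCOCc1ccc(O)c(C(O)(c2ccc(OCOC)cc2)c2ccc(OCOC)cc2)c1C#Cc1ccc(OCOC)cc1 | intermediate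
18 | 2-{hydroxybis[4-(methoxymethoxy)phenyl]methyl}-4-[(methoxymethoxy)methyl]-3-{[4-(methoxymethoxy)phenyl]ethynyl}phenyl trifluoromethanesulfonate | COCOCc1ccc(OS(=O)(=O)C(F)(F)F)c(C(O)(c2ccc(OCOC)cc2)c2ccc(OCOC)cc2)c1C#Cc1ccc(OCOC)cc1 | intermediate
19 | 4-bromoresorcinol | Oc1ccc(Br)c(O)c1 | starting material
20 | 1-bromo-2,4-bis(methoxymethoxy)benzene | COCOc1ccc(Br)c(OCOC)c1 | intermediate
21 | [2,4-bis(methoxymethoxy)phenyl]lithium | COCOc1ccc([Li])c(OCOC)c1 | intermediate
22 | 2-[2,4-bis(methoxymethoxy)phenyl]-4,4,5,5-tetramethyl-1,3,2-dioxaborolane | COCOc1ccc(B2OC(C)(C)C(C)(C)O2)c(OCOC)c1 | intermediate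
23 | [2',4'-bis(methoxymethoxy)-4-[(methoxymethoxy)methyl]-3-{[4-(methoxymethoxy)phenyl]ethynyl}-[1,1'-biphenyl]-2-yl]bis[4-(methoxymethoxy)phenyl]methanol | COCOCc1ccc(-c2ccc(OCOC)cc2OCOC)c(C(O)(c2ccc(OCOC)cc2)c2ccc(OCOC)cc2)c1C#Cc1ccc(OCOC)cc1 | intermediate
24 | [2',4'-dihydroxy-4-(hydroxymethyl)-3-[(4-hydroxyphenyl)ethynyl]-[1,1'-biphenyl]-2-yl]bis(4-hydroxyphenyl)methanol | OCc1ccc(-c2ccc(O)cc2O)c(C(O)(c2ccc(O)cc2)c2ccc(O)cc2)c1C#Cc1ccc(O)cc1 | intermediate
25 | selaginellin F, 4-{[2',4'-dihydroxy-4-(hydroxymethyl)-3-[(4-hydroxyphenyl)ethynyl]-[1,1'-biphenyl]-2-yl](4-hydroxyphenyl)methylidene}cyclohexa-2,5-dien-1-one | O=C1C=CC(=C(c2ccc(O)cc2)c2c(-c3ccc(O)cc3O)ccc(CO)c2C#Cc2ccc(O)cc2)C=C1 | target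

## Step count and least certain steps

Total: 15 steps. Longest linear sequence: 10 steps (steps 4, 5, 6, 7, 8, 9, 10, 11, 14 and 15, from 6 to 25).

**Step 9 (key step).** The most likely failure is incomplete capture of the crowded arylmagnesium 15 by the electron-rich ketone 5, with surplus 12 competing for the ketone, so that 15 is simply protonated on work-up. A second failure is slow acetylide addition, which lets 13 add to 14. The first adjustment is LaCl3·2LiCl in the trapping stage. The fallback separates the two bond formations and keeps the aryne disconnection. It sets out from 15, generated from 11 and 12 exactly as in step 9. 15 is quenched with I2 at −78 to 0 °C to give the aryl iodide 2-iodo-4-[(methoxymethoxy)methyl]-3-{[4-(methoxymethoxy)phenyl]ethynyl}-1-(prop-2-en-1-yloxy)benzene F1, which is purified. Iodine–lithium exchange with n-BuLi in THF at −78 °C gives the more nucleophilic aryllithium {3-[(methoxymethoxy)methyl]-2-{[4-(methoxymethoxy)phenyl]ethynyl}-6-(prop-2-en-1-yloxy)phenyl}lithium F2, which is added to 5 in the absence of any competing acetylide. The fallback returns to the route at 16.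

**Step 14.** The triflate lies beside the triarylcarbinol, so oxidative addition and transmetalation may be slow. Hydrolysis of the triflate and protodeboronation of the electron-rich boronate can then take over. The neighbouring alkoxide may also bind palladium and open paths such as β-aryl elimination or attack on the alkyne. The fallback replaces the base-mediated boron coupling by a base-free Negishi coupling. Aryllithium 21, made from 20 as in step 13, is transmetalated with ZnCl2 to [2,4-bis(methoxymethoxy)phenyl]zinc chloride F3. F3 is used in excess, one equivalent being consumed by the carbinol proton, and is coupled with 18 under Pd(OAc)2 and SPhos in THF at rt to 40 °C. The fallback returns to the route at 23.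

**Step 15.** The Cm cation may be captured by the ortho oxygen of ring B (ring–chain tautomerism to a 6H-benzo[c]chromene). Formaldehyde equivalents may alkylate the resorcinol ring if the methanol trap is insufficient, and the benzylic MOM ether may cleave incompletely. The fallback accepts the ring closure and reverses it under base. From 23, the same acid treatment is driven to the closed isomer 6,6-bis(4-hydroxyphenyl)-8-(hydroxymethyl)-7-[(4-hydroxyphenyl)ethynyl]-6H-benzo[c]chromen-3-ol F4. F4 is then opened with K2CO3 in aqueous MeOH at rt, where the para-phenoxide expels the ring B aryloxide in a 1,6-elimination of the E1cB type. Neutralisation into pH 7 buffer at 0 °C should give 25 without acid to catalyse re-closure. The fallback returns to the route at 25.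

**Step 4.** Iodination may occur partly at C5 or twice, giving mixtures that are hard to separate at the start of the longest sequence. The fallback fixes the iodine position before the formyl group is introduced. Commercial 2-iodobenzene-1,3-diol F5 is formylated under Vilsmeier–Haack conditions (POCl3, DMF, then water). The only open activated positions are equivalent, each para to one hydroxyl and ortho to the other, so 7 is the sole regioisomer possible. The fallback returns to the route at 7.

## Further compounds

F1 | step 9 | 2-iodo-4-[(methoxymethoxy)methyl]-3-{[4-(methoxymethoxy)phenyl]ethynyl}-1-(prop-2-en-1-yloxy)benzene | C=CCOc1ccc(COCOC)c(C#Cc2ccc(OCOC)cc2)c1I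
F2 | step 9 | {3-[(methoxymethoxy)methyl]-2-{[4-(methoxymethoxy)phenyl]ethynyl}-6-(prop-2-en-1-yloxy)phenyl}lithium | C=CCOc1ccc(COCOC)c(C#Cc2ccc(OCOC)cc2)c1[Li]
F3 | step 14 | [2,4-bis(methoxymethoxy)phenyl]zinc chloride | COCOc1ccc([Zn]Cl)c(OCOC)c1
F4 | step 15 | 6,6-bis(4-hydroxyphenyl)-8-(hydroxymethyl)-7-[(4-hydroxyphenyl)ethynyl]-6H-benzo[c]chromen-3-ol | OCc1ccc2c(c1C#Cc1ccc(O)cc1)C(c1ccc(O)cc1)(c1ccc(O)cc1)Oc1cc(O)ccc1-2
F5 | step 4 | 2-iodobenzene-1,3-diol | Oc1cccc(O)c1I
A1 | alternative 1 | 2-ethynyl-5-(methoxymethoxy)phenyl 3-[diisopropyl(prop-2-yn-1-yloxy)silyl]prop-2-ynoate | COCOc1ccc(C#C)c(OC(=O)C#C[Si](C(C)C)(C(C)C)OCC#C)c1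
A2 | alternative 1 | oxasilole-fused 3-(methoxymethoxy)-6H-benzo[c]chromen-6-one (diisopropylsilyl on C6 of ring A, CH2O on C5) | COCOc1ccc2c(c1)OC(=O)c1c3c(ccc12)CO[Si]3(C(C)C)C(C)C
A3 | alternative 2 | 1,5-bis[4-(methoxymethoxy)phenyl]penta-2,4-diyn-1-one | COCOc1ccc(C(=O)C#CC#Cc2ccc(OCOC)cc2)cc1
A4 | alternative 2 | tert-butyl{[(2E,4E)-5-[2,4-bis(methoxymethoxy)phenyl]penta-2,4-dien-1-yl]oxy}dimethylsilane | CC(C)(C)[Si](C)(C)OC/C=C/C=C/c1ccc(OCOC)cc1OCOC
A5 | alternative 2 | [6-[2,4-bis(methoxymethoxy)phenyl]-3-[(tert-butyldimethylsilyloxy)methyl]-2-{[4-(methoxymethoxy)phenyl]ethynyl}phenyl][4-(methoxymethoxy)phenyl]methanone | CC(C)(C)[Si](C)(C)OCc1ccc(-c2ccc(OCOC)cc2OCOC)c(C(=O)c2ccc(OCOC)cc2)c1C#Cc1ccc(OCOC)cc1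
A6 | alternative 3 | 2-iodo-2',4'-bis(methoxymethoxy)-4-[(methoxymethoxy)methyl]-[1,1'-biphenyl]-3-carbaldehyde | COCOCc1ccc(-c2ccc(OCOC)cc2OCOC)c(I)c1C=O
A7 | alternative 3 | 1,2-bis[4-(methoxymethoxy)phenyl]ethyne | COCOc1ccc(C#Cc2ccc(OCOC)cc2)cc1
A8 | alternative 3 | 4-[2,4-bis(methoxymethoxy)phenyl]-7-[(methoxymethoxy)methyl]-2,3-bis[4-(methoxymethoxy)phenyl]-1H-inden-1-one | COCOCc1ccc(-c2ccc(OCOC)cc2OCOC)c2c1C(=O)C(c1ccc(OCOC)cc1)=C2c1ccc(OCOC)cc1
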